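**Strategy**

Ring A is disconnected at C3a–C4 and C7a–C7. Removing C4–C7 leaves a trans-4,5-disubstituted γ-butyrolactone that already holds O1, C2 with its guaiacyl ring, C3 with the C9 arm, C3a as α-carbon and C7a as carbonyl carbon; this enolisable C3a–C7a(=O)–O1 unit is the feature exploited. The missing carbons, the C7 methoxyl and a C5 ester are supplied by a 3-methoxy-2-pyrone-5-carboxylate. In one operation the lactone's O-silyl ketene acetal adds to the pyrone in an inverse-demand Diels–Alder reaction, and loss of CO2 and silanol completes the benzene ring. The precursor is the trimethylsilyl ketene acetal of a bis-silyl-protected lactone whose C2 and C3 centres come from an auxiliary-controlled syn-aldol/lactonisation.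

Key step: step 11

Remark: atom labels are those of the 2,3-dihydro-1-benzofuran core of the target (O1, C2, C3, C3a, C4–C7, C7a; C9 is the CH2O carbon on C3); the sp3 centres created transiently in the key step arise as mixtures and are left undefined, since all of them become aromatic.

**Route**

Step 1
Reactants: 1 vanillin (4-hydroxy-3-methoxybenzaldehyde)
Product: 2 3-methoxy-4-(triisopropylsilyloxy)benzaldehyde
Conditions: TIPSCl, imidazole, DMF, rt
Reagents that add atoms: triisopropylsilyl chloride, CC(C)[Si](Cl)(C(C)C)C(C)C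
Why: Imidazole-promoted O-silylation of the phenol; the bulky aryl TIPS ether removes the acidic OH before the enolate chemistry and should resist the later basic, reductive and acidic steps.

Step 2
Reactants: 3 (R)-4-benzyl-1,3-oxazolidin-2-one; 4 methyl 4-chloro-4-oxobutanoate
Product: 5 methyl 4-[(4R)-4-benzyl-2-oxo-1,3-oxazolidin-3-yl]-4-oxobutanoate
Conditions: n-BuLi, THF, −78 °C; then 4, −78 to 0 °C
Reagents that add atoms: none
Why: N-acylation of the lithiated oxazolidinone by the acid chloride (imide formation), the methyl ester being far less electrophilic at low temperature.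

Step 3
Reactants: 5 methyl 4-[(4R)-4-benzyl-2-oxo-1,3-oxazolidin-3-yl]-4-oxobutanoate; 2 3-methoxy-4-(triisopropylsilyloxy)benzaldehyde
Product: 7 (4R)-4-benzyl-3-{(2R,3R)-2-[3-methoxy-4-(triisopropylsilyloxy)phenyl]-5-oxooxolane-3-carbonyl}-1,3-oxazolidin-2-one, via syn-aldol adduct 6 (not isolated)
Conditions: Bu2BOTf, iPr2NEt, CH2Cl2, 0 °C; 2, −78 to 0 °C; H2O2, pH 7 buffer, MeOH; then PPTS (cat.), toluene, 60 °C
Reagents that add atoms: none
Why: Evans boron syn-aldol then lactonisation: soft enolisation is selective for the imide, the Z-boron enolate reacts through a Zimmerman–Traxler chair on the face away from the benzyl group of the (R)-auxiliary to set the future C3 (α-carbon) and C2 (carbinol) as the R,R syn pair, and acyl transfer of the methyl ester to the new hydroxyl with retention should give the trans lactone.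

Step 4
Reactants: 7 (4R)-4-benzyl-3-{(2R,3R)-2-[3-methoxy-4-(triisopropylsilyloxy)phenyl]-5-oxooxolane-3-carbonyl}-1,3-oxazolidin-2-one
Product: 8 (2R,3R)-2-[3-methoxy-4-(triisopropylsilyloxy)phenyl]-5-oxooxolane-3-carboxylic acid
Conditions: LiOH, H2O2, THF/H2O, 0 °C; Na2SO3; then HCl (1 M) to pH 2
Reagents that add atoms: hydrogen peroxide (as LiOOH), OO
Why: Hydroperoxide cleavage of the N-acyloxazolidinone: LiOOH attacks the exocyclic imide carbonyl selectively at 0 °C, any opened lactone can only reclose to the same γ-lactone on acidification, and neither stereocentre is involved (trans is also the thermodynamic isomer).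

Step 5
Reactants: 8 (2R,3R)-2-[3-methoxy-4-(triisopropylsilyloxy)phenyl]-5-oxooxolane-3-carboxylic acid
Product: 9 (4S,5R)-4-(hydroxymethyl)-5-[3-methoxy-4-(triisopropylsilyloxy)phenyl]oxolan-2-one
Conditions: BH3·SMe2, THF, 0 °C to rt; MeOH quench
Reagents that add atoms: none
Why: Chemoselective borane reduction of a carboxylic acid (through the acyloxyborane) beside the much less reactive lactone, under non-basic conditions that avoid translactonisation; the change of descriptor at the former C3 of the oxolane is only a priority change.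

Step 6
Reactants: 9 (4S,5R)-4-(hydroxymethyl)-5-[3-methoxy-4-(triisopropylsilyloxy)phenyl]oxolan-2-one
Product: 10 (4S,5R)-4-{[(tert-butyldimethylsilyl)oxy]methyl}-5-[3-methoxy-4-(triisopropylsilyloxy)phenyl]oxolan-2-one
Conditions: TBSCl, imidazole, CH2Cl2, 0 °C to rt
Reagents that add atoms: tert-butyldimethylsilyl chloride, CC(C)(C)[Si](C)(C)Cl
Why: Imidazole-promoted silylation of the primary alcohol; the alkyl TBS ether tolerates amide base and heat and can later be removed by acid without touching the aryl TIPS ether.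

Step 7
Reactants: 10 (4S,5R)-4-{[(tert-butyldimethylsilyl)oxy]methyl}-5-[3-methoxy-4-(triisopropylsilyloxy)phenyl]oxolan-2-one
Product: 11 (2R,3S)-3-{[(tert-butyldimethylsilyl)oxy]methyl}-2-[3-methoxy-4-(triisopropylsilyloxy)phenyl]-5-(trimethylsilyloxy)-2,3-dihydrofuran
Conditions: LiN(iPr)2, THF, −78 °C; TMSCl, −78 °C to rt; evaporation, pentane, filtration (no aqueous work-up), used at once
Reagents that add atoms: trimethylsilyl chloride, C[Si](C)(C)Cl
Why: Kinetic deprotonation of the lactone α-CH2 (future C3a) and O-silylation of the enolate (silyl ketene acetal formation); there is no β-leaving group, C2 and C3 are not acidic, and the non-aqueous work-up spares the hydrolytically labile product.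

Step 8
Reactants: 12 dimethyl 2-oxopentanedioate
Product: 14 dimethyl 2-methoxypent-2-enedioate (E/Z mixture), via dimethyl ketal 13 (not isolated)
Conditions: HC(OMe)3, MeOH, TsOH·H2O (cat.), reflux; then 150 °C with distillation of MeOH
Reagents that add atoms: trimethyl orthoformate, COC(OC)OC; methanol, CO
Why: Acid-catalysed ketalisation with orthoformate followed by acid-catalysed thermal loss of methanol (enol ether formation), which can only occur towards C3; the pyrone is built de novo because 3-halo-2-pyrones are opened and ring-contracted by alkoxide and so cannot simply be methoxylated.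

Step 9
Reactants: 14 dimethyl 2-methoxypent-2-enedioate
Product: 15 dimethyl 4-[(dimethylamino)methylidene]-2-methoxypent-2-enedioate
Conditions: Me2NCH(OMe)2, toluene, 80 °C
Reagents that add atoms: N,N-dimethylformamide dimethyl acetal, COC(OC)N(C)C
Why: Aminomethylenation of an active methylene with an amide acetal: C4 is α to one ester and vinylogous to the other, and it is the only acidic carbon that carries the two hydrogens needed for condensation.

Step 10
Reactants: 15 dimethyl 4-[(dimethylamino)methylidene]-2-methoxypent-2-enedioate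
Product: 17 methyl 3-methoxy-2-oxo-2H-pyran-5-carboxylate, via hydroxymethylene enol 16 (not isolated)
Conditions: HCl (1 M aq.), THF, rt; then PPTS (cat.), toluene, 100 °C
Reagents that add atoms: water, O
Why: Acid hydrolysis of the vinylogous carbamate to the enol and enol lactonisation onto the C1 ester (the coumalate-type 2-pyrone ring closure); the push–pull diene isomerises about C2=C3 so that the closing geometry is reachable, and loss of methanol is driven by formation of the conjugated pyrone.

Step 11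
Reactants: 11 (2R,3S)-3-{[(tert-butyldimethylsilyl)oxy]methyl}-2-[3-methoxy-4-(triisopropylsilyloxy)phenyl]-5-(trimethylsilyloxy)-2,3-dihydrofuran; 17 methyl 3-methoxy-2-oxo-2H-pyran-5-carboxylate
Product: 20 methyl (2R,3S)-3-{[(tert-butyldimethylsilyl)oxy]methyl}-7-methoxy-2-[3-methoxy-4-(triisopropylsilyloxy)phenyl]-2,3-dihydro-1-benzofuran-5-carboxylate, via bridged lactone cycloadduct 18 (not isolated), via cyclohexadiene silyl ketal 19 (not isolated)
Conditions: 17 (1.5 equiv), toluene, 100 °C, sealed tube; then CSA (cat.), CH2Cl2, 0 °C to rt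
Reagents that add atoms: none
Why: The electron-rich C3a=C7a ketene acetal is the 2π partner and the ester-activated pyrone the 4π partner of an inverse-electron-demand Diels–Alder reaction that runs asynchronously: nucleophilic C3a bonds to pyrone C6 (β to the ester) and the oxocarbenium-like C7a then closes onto pyrone C3, so six-membered ring A is closed by intermolecular [4+2] cycloaddition. Cycloreversion of bridged lactone 18 expels CO2 to give cyclohexadiene 19, and acid-promoted 1,2-elimination of trimethylsilanol across C3a–C7a aromatises it. The closest known reaction type is the alkoxybenzoate synthesis from 2-pyrone-5-carboxylates and ketene acetals. No stereocentre is created, because every sp3 carbon formed ends up aromatic, and C2 and C3 lie outside the reacting π system and keep their configuration. The regioselectivity needed is secured by the matched polarisation of the partners (ketene acetal β-carbon to the pyrone carbon β to the ester), which places O1 para to the ester and ortho to the methoxyl. The choice of leaving group in the elimination (silanolate rather than O1) is backed up by the acid treatment, since a ring-opened phenol would reclose through the para-silyloxybenzylic cation at C2 to the same trans-dihydrobenzofuran under control of the untouched C3 centre.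

Step 12
Reactants: 20 methyl (2R,3S)-3-{[(tert-butyldimethylsilyl)oxy]methyl}-7-methoxy-2-[3-methoxy-4-(triisopropylsilyloxy)phenyl]-2,3-dihydro-1-benzofuran-5-carboxylate
Product: 21 [(2R,3S)-3-{[(tert-butyldimethylsilyl)oxy]methyl}-7-methoxy-2-[3-methoxy-4-(triisopropylsilyloxy)phenyl]-2,3-dihydro-1-benzofuran-5-yl]methanol
Conditions: iBu2AlH, CH2Cl2, −78 °C; aqueous potassium sodium tartrate
Reagents that add atoms: none
Why: Hydride reduction of the aryl ester to the benzylic alcohol; both silyl ethers and the cyclic benzylic ether are inert to the aluminium hydride at low temperature.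

Step 13
Reactants: 21 [(2R,3S)-3-{[(tert-butyldimethylsilyl)oxy]methyl}-7-methoxy-2-[3-methoxy-4-(triisopropylsilyloxy)phenyl]-2,3-dihydro-1-benzofuran-5-yl]methanol
Product: 22 (2R,3S)-3-{[(tert-butyldimethylsilyl)oxy]methyl}-7-methoxy-2-[3-methoxy-4-(triisopropylsilyloxy)phenyl]-2,3-dihydro-1-benzofuran-5-carbaldehyde
Conditions: MnO2, CH2Cl2, rt
Reagents that add atoms: none
Why: Selective MnO2 oxidation of a benzylic alcohol, which stops at the aldehyde.

Step 14
Reactants: 22 (2R,3S)-3-{[(tert-butyldimethylsilyl)oxy]methyl}-7-methoxy-2-[3-methoxy-4-(triisopropylsilyloxy)phenyl]-2,3-dihydro-1-benzofuran-5-carbaldehyde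
Product: 23 (E)-3-[(2R,3S)-3-{[(tert-butyldimethylsilyl)oxy]methyl}-7-methoxy-2-[3-methoxy-4-(triisopropylsilyloxy)phenyl]-2,3-dihydro-1-benzofuran-5-yl]prop-2-enal
Conditions: Ph3P=CHCHO (1.3 equiv), toluene, 80 °C
Reagents that add atoms: (triphenylphosphoranylidene)acetaldehyde, O=CC=P(c1ccccc1)(c1ccccc1)c1ccccc1
Why: Wittig olefination with the stabilised formylmethylene ylide, which should give the E-enal, a small excess of ylide limiting a second homologation.

Step 15
Reactants: 23 (E)-3-[(2R,3S)-3-{[(tert-butyldimethylsilyl)oxy]methyl}-7-methoxy-2-[3-methoxy-4-(triisopropylsilyloxy)phenyl]-2,3-dihydro-1-benzofuran-5-yl]prop-2-enal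
Product: 24 (E)-3-[(2R,3S)-3-(hydroxymethyl)-7-methoxy-2-[3-methoxy-4-(triisopropylsilyloxy)phenyl]-2,3-dihydro-1-benzofuran-5-yl]prop-2-enal
Conditions: AcOH/THF/H2O (3:1:1), rt
Reagents that add atoms: none
Why: Acid-catalysed solvolysis of a silyl ether: a primary alkyl TBS ether is cleaved by aqueous acetic acid much faster than the hindered, acid-resistant aryl TIPS ether, and the enal tolerates the medium.

Step 16
Reactants: 24 (E)-3-[(2R,3S)-3-(hydroxymethyl)-7-methoxy-2-[3-methoxy-4-(triisopropylsilyloxy)phenyl]-2,3-dihydro-1-benzofuran-5-yl]prop-2-enal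
Product: 25 [(2R,3S)-7-methoxy-2-[3-methoxy-4-(triisopropylsilyloxy)phenyl]-5-[(E)-3-oxoprop-1-enyl]-2,3-dihydro-1-benzofuran-3-yl]methyl 3-methylbutanoate
Conditions: isovaleryl chloride, pyridine, DMAP (cat.), CH2Cl2, 0 °C
Reagents that add atoms: 3-methylbutanoyl chloride, CC(C)CC(Cl)=O
Why: DMAP-catalysed esterification of the primary alcohol with the acid chloride; the phenol is still silylated, so only the C9 hydroxyl can react.

Step 17
Reactants: 25 [(2R,3S)-7-methoxy-2-[3-methoxy-4-(triisopropylsilyloxy)phenyl]-5-[(E)-3-oxoprop-1-enyl]-2,3-dihydro-1-benzofuran-3-yl]methyl 3-methylbutanoate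
Product: 26 [(2R,3S)-2-(4-hydroxy-3-methoxyphenyl)-7-methoxy-5-[(E)-3-oxoprop-1-enyl]-2,3-dihydro-1-benzofuran-3-yl]methyl 3-methylbutanoate (CNP0272976.1)
Conditions: Bu4NF, AcOH, THF, 0 °C
Reagents that add atoms: none
Why: Fluoride-mediated cleavage of the aryl silyl ether, buffered with acetic acid so that the ester and the enal are not exposed to basic fluoride or free phenoxide.

**Compound list**

1 | vanillin (4-hydroxy-3-methoxybenzaldehyde) | COc1cc(C=O)ccc1O | starting material
2 | 3-methoxy-4-(triisopropylsilyloxy)benzaldehyde | COc1cc(C=O)ccc1O[Si](C(C)C)(C(C)C)C(C)C | intermediate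
3 | (R)-4-benzyl-1,3-oxazolidin-2-one | O=C1N[C@H](Cc2ccccc2)CO1 | starting material
4 | methyl 4-chloro-4-oxobutanoate | COC(=O)CCC(Cl)=O | starting material
5 | methyl 4-[(4R)-4-benzyl-2-oxo-1,3-oxazolidin-3-yl]-4-oxobutanoate | COC(=O)CCC(=O)N1[C@H](Cc2ccccc2)COC1=O | intermediate
6 | methyl (3R,4R)-3-{[(4R)-4-benzyl-2-oxo-1,3-oxazolidin-3-yl]carbonyl}-4-hydroxy-4-[3-methoxy-4-(triisopropylsilyloxy)phenyl]butanoate (syn-aldol adduct, not isolated) | COC(=O)C[C@@H](C(=O)N1[C@H](Cc2ccccc2)COC1=O)[C@@H](O)c1ccc(O[Si](C(C)C)(C(C)C)C(C)C)c(OC)c1 | intermediate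
7 | (4R)-4-benzyl-3-{(2R,3R)-2-[3-methoxy-4-(triisopropylsilyloxy)phenyl]-5-oxooxolane-3-carbonyl}-1,3-oxazolidin-2-one (trans lactone) | O=C1C[C@@H](C(=O)N2[C@H](Cc3ccccc3)COC2=O)[C@H](c2ccc(O[Si](C(C)C)(C(C)C)C(C)C)c(OC)c2)O1 | intermediate
8 | (2R,3R)-2-[3-methoxy-4-(triisopropylsilyloxy)phenyl]-5-oxooxolane-3-carboxylic acid | O=C1C[C@@H](C(=O)O)[C@H](c2ccc(O[Si](C(C)C)(C(C)C)C(C)C)c(OC)c2)O1 | intermediate
9 | (4S,5R)-4-(hydroxymethyl)-5-[3-methoxy-4-(triisopropylsilyloxy)phenyl]oxolan-2-one | O=C1C[C@@H](CO)[C@H](c2ccc(O[Si](C(C)C)(C(C)C)C(C)C)c(OC)c2)O1 | intermediate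
10 | (4S,5R)-4-{[(tert-butyldimethylsilyl)oxy]methyl}-5-[3-methoxy-4-(triisopropylsilyloxy)phenyl]oxolan-2-one | COc1cc([C@@H]2OC(=O)C[C@H]2CO[Si](C)(C)C(C)(C)C)ccc1O[Si](C(C)C)(C(C)C)C(C)C | intermediate
11 | (2R,3S)-3-{[(tert-butyldimethylsilyl)oxy]methyl}-2-[3-methoxy-4-(triisopropylsilyloxy)phenyl]-5-(trimethylsilyloxy)-2,3-dihydrofuran (trimethylsilyl ketene acetal of 10) | COc1cc([C@@H]2OC(O[Si](C)(C)C)=C[C@H]2CO[Si](C)(C)C(C)(C)C)ccc1O[Si](C(C)C)(C(C)C)C(C)C | intermediate
12 | dimethyl 2-oxopentanedioate | COC(=O)CCC(=O)C(=O)OC | starting material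
13 | dimethyl 2,2-dimethoxypentanedioate (not isolated) | COC(=O)CCC(OC)(OC)C(=O)OC | intermediate
14 | dimethyl 2-methoxypent-2-enedioate (E/Z mixture) | COC(=O)CC=C(OC)C(=O)OC | intermediate
15 | dimethyl 4-[(dimethylamino)methylidene]-2-methoxypent-2-enedioate (geometry undefined) | COC(=O)C(=CN(C)C)C=C(OC)C(=O)OC | intermediate
16 | dimethyl 4-(hydroxymethylidene)-2-methoxypent-2-enedioate (enol, geometry undefined, not isolated) | COC(=O)C(=CO)C=C(OC)C(=O)OC | intermediate
17 | methyl 3-methoxy-2-oxo-2H-pyran-5-carboxylate | COC(=O)C1=COC(=O)C(OC)=C1 | intermediate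
18 | bridged lactone cycloadduct: methyl 4-methoxy-3-oxo-2-oxabicyclo[2.2.2]oct-5-ene-6-carboxylate fused across C7–C8 to the 2-aryl-3-(silyloxymethyl)oxolane, OTMS on the ring-fusion acetal carbon; C2 R and C3 S as in 11, new centres a mixture (not isolated) | COC(=O)C1=CC2(OC)C(=O)OC1C3C2(O[Si](C)(C)C)O[C@@H](c4ccc(O[Si](C(C)C)(C(C)C)C(C)C)c(OC)c4)[C@@H]3CO[Si](C)(C)C(C)(C)C | intermediate
19 | methyl (2R,3S)-3-{[(tert-butyldimethylsilyl)oxy]methyl}-7-methoxy-2-[3-methoxy-4-(triisopropylsilyloxy)phenyl]-7a-(trimethylsilyloxy)-2,3,3a,7a-tetrahydro-1-benzofuran-5-carboxylate, C3a/C7a undefined (not isolated) | COC(=O)C1=CC2C(O[Si](C)(C)C)(O[C@@H](c3ccc(O[Si](C(C)C)(C(C)C)C(C)C)c(OC)c3)[C@@H]2CO[Si](C)(C)C(C)(C)C)C(OC)=C1 | intermediate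
20 | methyl (2R,3S)-3-{[(tert-butyldimethylsilyl)oxy]methyl}-7-methoxy-2-[3-methoxy-4-(triisopropylsilyloxy)phenyl]-2,3-dihydro-1-benzofuran-5-carboxylate (trans) | COc1cc([C@@H]2Oc3c(OC)cc(C(=O)OC)cc3[C@H]2CO[Si](C)(C)C(C)(C)C)ccc1O[Si](C(C)C)(C(C)C)C(C)C | intermediate
21 | [(2R,3S)-3-{[(tert-butyldimethylsilyl)oxy]methyl}-7-methoxy-2-[3-methoxy-4-(triisopropylsilyloxy)phenyl]-2,3-dihydro-1-benzofuran-5-yl]methanol | COc1cc([C@@H]2Oc3c(OC)cc(CO)cc3[C@H]2CO[Si](C)(C)C(C)(C)C)ccc1O[Si](C(C)C)(C(C)C)C(C)C | intermediate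
22 | (2R,3S)-3-{[(tert-butyldimethylsilyl)oxy]methyl}-7-methoxy-2-[3-methoxy-4-(triisopropylsilyloxy)phenyl]-2,3-dihydro-1-benzofuran-5-carbaldehyde | COc1cc([C@@H]2Oc3c(OC)cc(C=O)cc3[C@H]2CO[Si](C)(C)C(C)(C)C)ccc1O[Si](C(C)C)(C(C)C)C(C)C | intermediate
23 | (E)-3-[(2R,3S)-3-{[(tert-butyldimethylsilyl)oxy]methyl}-7-methoxy-2-[3-methoxy-4-(triisopropylsilyloxy)phenyl]-2,3-dihydro-1-benzofuran-5-yl]prop-2-enal | COc1cc([C@@H]2Oc3c(OC)cc(/C=C/C=O)cc3[C@H]2CO[Si](C)(C)C(C)(C)C)ccc1O[Si](C(C)C)(C(C)C)C(C)C | intermediate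
24 | (E)-3-[(2R,3S)-3-(hydroxymethyl)-7-methoxy-2-[3-methoxy-4-(triisopropylsilyloxy)phenyl]-2,3-dihydro-1-benzofuran-5-yl]prop-2-enal | COc1cc([C@@H]2Oc3c(OC)cc(/C=C/C=O)cc3[C@H]2CO)ccc1O[Si](C(C)C)(C(C)C)C(C)C | intermediate
25 | [(2R,3S)-7-methoxy-2-[3-methoxy-4-(triisopropylsilyloxy)phenyl]-5-[(E)-3-oxoprop-1-enyl]-2,3-dihydro-1-benzofuran-3-yl]methyl 3-methylbutanoate | COc1cc([C@@H]2Oc3c(OC)cc(/C=C/C=O)cc3[C@H]2COC(=O)CC(C)C)ccc1O[Si](C(C)C)(C(C)C)C(C)C | intermediate
26 | [(2R,3S)-2-(4-hydroxy-3-methoxyphenyl)-7-methoxy-5-[(E)-3-oxoprop-1-enyl]-2,3-dihydro-1-benzofuran-3-yl]methyl 3-methylbutanoate (CNP0272976.1) | COc1cc([C@@H]2Oc3c(OC)cc(/C=C/C=O)cc3[C@H]2COC(=O)CC(C)C)ccc1O | target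

**Step count and risks**

Total steps: 17. Longest linear sequence: 13 steps (steps 1, 3–7, 11–17; the pyrone branch, steps 8–10, joins at step 11).

The three steps most likely to fail:

1. Step 11. The cycloaddition may be too slow, because the C3 methoxyl makes the pyrone less electron-poor and crowds the carbon that must bond to the fully substituted C7a. The moisture-sensitive ketene acetal would then be lost by protodesilylation or stop at a Michael adduct. The fallback installs the C7 oxygen after the benzannulation; it sets out from 11 and comes back at 20. Commercial methyl coumalate is brominated (Br2, CH2Cl2, then Et3N) to the more electron-poor diene methyl 3-bromo-2-oxo-2H-pyran-5-carboxylate F1. Heating 11 with F1 (toluene, 60 °C; then CSA cat.) should give methyl (2R,3S)-7-bromo-3-{[(tert-butyldimethylsilyl)oxy]methyl}-2-[3-methoxy-4-(triisopropylsilyloxy)phenyl]-2,3-dihydro-1-benzofuran-5-carboxylate F2. Miyaura borylation (B2pin2, Pd(dppf)Cl2, KOAc, dioxane, 80 °C) should lead to the 7-(4,4,5,5-tetramethyl-1,3,2-dioxaborolan-2-yl) analogue F3. Oxidation with NaBO3·4H2O in THF/H2O should give the 7-hydroxy analogue F4, and O-methylation (MeI, K2CO3, acetone) returns the route to 20.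

2. Step 10. Under the aqueous acid needed to unmask the enamine, hydrolysis of the α-methoxy enol ether or of the esters may outrun lactonisation, or the enol may be diverted into a five-membered closure onto C2. The fallback brings in C6 with its oxygen already attached and closes the ring without an aqueous or strong-acid stage; it sets out from 14 and comes back at 17. Claisen formylation of 14 (NaH, HCO2Me, THF, 0 °C to rt) should give the sodium enolate of dimethyl 4-(hydroxymethylidene)-2-methoxypent-2-enedioate F5. Neutralising it with one equivalent of AcOH liberates enol 16, which is heated in toluene at 100 °C to close thermally to 17.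

3. Step 14. The formyl ylide may react sluggishly with the electron-rich aldehyde while the product enal is homologated a second time to the dienal. The fallback builds the enal at the ester oxidation level; it sets out from 22 and comes back at 23. Wittig reaction of 22 with Ph3P=CHCO2Et (toluene, 80 °C) should give ethyl (E)-3-[(2R,3S)-3-{[(tert-butyldimethylsilyl)oxy]methyl}-7-methoxy-2-[3-methoxy-4-(triisopropylsilyloxy)phenyl]-2,3-dihydro-1-benzofuran-5-yl]prop-2-enoate F6. Reduction with iBu2AlH (CH2Cl2, −78 °C) should give the corresponding (E)-prop-2-en-1-ol F7, and MnO2 oxidation (CH2Cl2, rt) returns the route to 23.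

Further compounds
F1 | step 11 | methyl 3-bromo-2-oxo-2H-pyran-5-carboxylate | COC(=O)C1=COC(=O)C(Br)=C1
F2 | step 11 | methyl (2R,3S)-7-bromo-3-{[(tert-butyldimethylsilyl)oxy]methyl}-2-[3-methoxy-4-(triisopropylsilyloxy)phenyl]-2,3-dihydro-1-benzofuran-5-carboxylate | COc1cc([C@@H]2Oc3c(Br)cc(C(=O)OC)cc3[C@H]2CO[Si](C)(C)C(C)(C)C)ccc1O[Si](C(C)C)(C(C)C)C(C)C
F3 | step 11 | methyl (2R,3S)-3-{[(tert-butyldimethylsilyl)oxy]methyl}-2-[3-methoxy-4-(triisopropylsilyloxy)phenyl]-7-(4,4,5,5-tetramethyl-1,3,2-dioxaborolan-2-yl)-2,3-dihydro-1-benzofuran-5-carboxylate | COc1cc([C@@H]2Oc3c(B4OC(C)(C)C(C)(C)O4)cc(C(=O)OC)cc3[C@H]2CO[Si](C)(C)C(C)(C)C)ccc1O[Si](C(C)C)(C(C)C)C(C)C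
F4 | step 11 | methyl (2R,3S)-3-{[(tert-butyldimethylsilyl)oxy]methyl}-7-hydroxy-2-[3-methoxy-4-(triisopropylsilyloxy)phenyl]-2,3-dihydro-1-benzofuran-5-carboxylate | COc1cc([C@@H]2Oc3c(O)cc(C(=O)OC)cc3[C@H]2CO[Si](C)(C)C(C)(C)C)ccc1O[Si](C(C)C)(C(C)C)C(C)C
F5 | step 10 | sodium enolate of dimethyl 4-(hydroxymethylidene)-2-methoxypent-2-enedioate (geometry undefined) | COC(=O)C(=C[O-])C=C(OC)C(=O)OC.[Na+]
F6 | step 14 | ethyl (E)-3-[(2R,3S)-3-{[(tert-butyldimethylsilyl)oxy]methyl}-7-methoxy-2-[3-methoxy-4-(triisopropylsilyloxy)phenyl]-2,3-dihydro-1-benzofuran-5-yl]prop-2-enoate | COc1cc([C@@H]2Oc3c(OC)cc(/C=C/C(=O)OCC)cc3[C@H]2CO[Si](C)(C)C(C)(C)C)ccc1O[Si](C(C)C)(C(C)C)C(C)C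
F7 | step 14 | (E)-3-[(2R,3S)-3-{[(tert-butyldimethylsilyl)oxy]methyl}-7-methoxy-2-[3-methoxy-4-(triisopropylsilyloxy)phenyl]-2,3-dihydro-1-benzofuran-5-yl]prop-2-en-1-ol | COc1cc([C@@H]2Oc3c(OC)cc(/C=C/CO)cc3[C@H]2CO[Si](C)(C)C(C)(C)C)ccc1O[Si](C(C)C)(C(C)C)C(C)C
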